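**Numbering used throughout.** Cyclobutane: C1 (H, CO2Me), C2 (H, CO2H), C3 (next to C2) and C4 (next to C1), each with a methyl group and a pyranone. Pyranone atoms are primed: O1', C2' (C=O), C3' (Me), C4' (OMe), C5' (H), C6' (bonded to the cyclobutane). Compounds 1–16 are those of the steps and the compound list.

## Analysis of the target

The target is a fully substituted cyclobutane in which C1 bears a methyl ester, C2 a free carboxylic acid, and the adjacent quaternary carbons C3 and C4 each bear a methyl group and a 4-methoxy-3-methyl-2-pyranon-6-yl ring attached through C6'. All four ring carbons are stereogenic (C1 R, C2 S, C3 R, C4 S in this numbering). The two carboxyl carbons are cis to each other and to both methyl groups, and the two pyranones share the opposite face. Without the ester/acid difference the molecule would have a mirror plane through the midpoints of C1–C2 and C3–C4, so the absolute configuration is only the choice of which of two enantiotopic carboxyl groups carries the methyl. The sensitive groups are the two 4-methoxy-2-pyranones (lactone and vinylogous ester, attacked by hydroxide and hard nucleophiles) and the C1–H and C2–H bonds, where base can epimerise the cis diester or, since each carboxyl is 1,3 to an acyl-level carbon, open the strained ring through an enolate. The difficulty is four contiguous stereocentres on a four-membered ring, two of them adjacent quaternary carbons, together with four carboxyl-level carbons that must be told apart: two become pyranones, one an ester, one an acid. The strategy rests on the carboxyl carbons on C1 and C2 lying anti to the carbonyl-level carbons on C3 and C4; if C3 and C4 are tied into a cis-fused anhydride, C1 and C2 are the alkene carbons of a bicyclic cyclobutene and their carboxyls occupy its exo face.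

## Retrosynthetic reasoning

**16 to 15.** The C1 ester C–O bond is cut and the ester/acid pair is returned to the meso cyclic anhydride 15. This is the only point where chirality enters. Placing it last keeps every earlier intermediate meso or racemic, so no enantiomeric purity can be lost on the way. The forward step must deliver the alcohol to one of two enantiotopic carbonyls under control of a cinchona alkaloid.

**15 to 13.** The anhydride is traced through diacid 14 to the meso dimethyl ester 13. Two identical, unreactive esters are what C1 and C2 need while the pyranones are built, and only a cis diacid can close to 15, which also checks the configuration.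

**13 to 10.** The second pyranone is cut at O1'–C2' (the lactone) and at C5'–C6'. This gives keto enoate 12, and then the acid chloride 11 of acid 10 plus the silyl ketene acetal 8 as a γ-carbon nucleophile. The cut is made here because C6' is the carboxyl carbon already on C4, and C2'–C5' with their methyl and methoxy groups arrive as one piece.

**10 to 4.** The first pyranone is cut in the same way, through keto acid 9 to anhydride 4 and 8. The anhydride is its own activated acyl donor and needs only a Lewis acid. The non-basic silyl nucleophile spares the C1–H and C2–H bonds next to the esters. A four-carbon unit that already carries the methoxy group is chosen over the doubly deprotonated form of 5. An O-methylation after ring opening would also esterify the liberated acid on C4 and make it indistinguishable from the C1/C2 esters.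

**8 to 5.** The Si–O bond of 8 is cut, back to the lithium dienolate 7 of enol ether 6, and 6 comes from the commercial keto ester 5 by O-methylation of its enol. Preparing 8 once as a distillable reagent lets one batch serve both pyranone constructions.

**4 to 3.** This is the key disconnection. The two exocyclic bonds C1–CO2Me and C2–CO2Me are cut, leaving the cyclobutene of 3. Both carboxyl carbons are then introduced in one operation, cis to each other, on a ring that already holds the two quaternary centres. C1/C2 emerge as esters while C3/C4 remain an anhydride, so the two pairs are differentiated from the start.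

**3 to 1 and 2.** Bonds C1–C4 and C2–C3 are cut in a [2+2] sense. The five-membered anhydride of 1 enforces the cis relationship of the two methyl groups.

## Alternatives that were turned down

**Alternative 1:** Both pyranones are disconnected at C5'–C6' and O1'–C2', back to the cis-3,4-diformyl cyclobutane diester A1 and two equivalents of the silyloxy diene A2, the same reagent as 8 of the chosen route. In the forward step a Lewis acid promotes a hetero-Diels–Alder reaction at each aldehyde and gives the bis(dihydropyranone) A3.
- For: the methoxy group comes with the diene, no basic carbon nucleophile meets the C1/C2 esters, and the new C6' centres are removed later. With a methyl and a tert-butyl ester in place, the acid can be released at the end by acid alone. On that last point this plan is stronger than the chosen endgame, which must cleave methyl esters beside two pyranones.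
- Against: A1 holds two neopentyl aldehydes cis on adjacent quaternary carbons, which should hydrate or close to a cyclic hemiacetal and react sluggishly. Reaching A1 means reducing two of four carboxyl carbons selectively. A3 then needs two dehydrogenations next to quaternary carbons, and the ester differentiation has to be solved earlier.
- Comparison: the chosen strategy uses the same diene as a γ-nucleophile toward acyl electrophiles, keeps all four carbons at the carboxyl oxidation level and reaches its key product in two steps.

**Alternative 2:** The C1–C2 bond is disconnected, back to the meso pyrrolidine A4 whose nitrogen bridges C1 and C2. In the forward step the nitrogen is aminated by a hypervalent-iodine nitrene source, nitrogen is lost and the 1,4-biradical closes to the diacetyl cyclobutane A5.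
- For: the contraction is stereospecific, so the relative configuration can be set on a five-membered ring. The two acetyl groups of A5 would let the pyranones be built from ketone enolates, with no hindered acyl electrophile. That is an advantage over the chosen route.
- Against: A4 is itself a pentasubstituted pyrrolidine with two adjacent quaternary carbons, no easier to assemble than the target core. The biradical has both radical centres stabilised by esters and a central bond flanked by acyl groups, which favours β-scission into two alkenes and loss of configuration.
- Comparison: the chosen route forms the ring by a photocycloaddition with no such fragmentation channel and is shorter to the first fully functionalised cyclobutane.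

**Alternative 3:** Bonds C1–C4 and C2–C3 are disconnected, back to 1 and maleic anhydride A6. In the forward step a sensitised crossed [2+2] photocycloaddition gives the cis,anti,cis dianhydride A7.
- For: one step from two commodity anhydrides gives the whole core with the anti relationship, without metal or carbon monoxide and without a facial question at a metal. On step count to the ring it is stronger. The two anhydrides of A7 are chemically different, one unsubstituted and one doubly α-methylated.
- Against: two homodimers and syn/anti isomers accompany the crossed product, and such dianhydrides are poorly soluble and hard to separate. The reactivity difference also runs the wrong way: the unhindered C1/C2 anhydride, which must survive as esters, opens first. It has to be turned into the diester in two more operations before the hindered anhydride can acylate carbon, which arrives at 4 anyway.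
- Comparison: the chosen key step gives 4 directly with the two pairs already at different functional levels. This alternative is kept as the fallback for the key step.

Key step: step 2

Assumption: the sense of the quinidine-mediated methanolysis of 15 is taken from the empirical model for simpler cis-fused succinic anhydrides; quinine would give the mirror-image half-ester.

## Route

Step 1
Reactants: 1 2,3-dimethylmaleic anhydride; 2 acetylene
Product: 3 (1R,5S)-1,5-dimethyl-3-oxabicyclo[3.2.0]hept-6-ene-2,4-dione (meso cis-1,2-dimethylcyclobut-3-ene-1,2-dicarboxylic anhydride)
Conditions: C2H2 (continuous stream), benzophenone (0.2 equiv), acetone, hν (medium-pressure Hg lamp, Pyrex), −40 °C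
Reagents that add atoms: none
Why: Triplet-sensitised [2+2] photocycloaddition of the anhydride alkene to the alkyne; the five-membered ring allows only a cis fusion, so meso 3 is the single possible stereoisomer. Cold, acetylene-saturated acetone keeps the alkyne in large excess over 1 and limits photodimerisation.

Step 2
Reactants: 3 (1R,5S)-1,5-dimethyl-3-oxabicyclo[3.2.0]hept-6-ene-2,4-dione
Product: 4 dimethyl (1R,2S,3R,4S)-3,4-dimethylcyclobutane-1,2,3,4-tetracarboxylate 3,4-anhydride (meso; both esters exo, cis to the two methyls and anti to the anhydride ring)
Conditions: PdCl2 (10 mol%), CuCl2 (3 equiv), NaOAc (3 equiv), CO (3 atm), MeOH–THF 1:4, 25 °C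
Reagents that add atoms: carbon monoxide, [C-]#[O+]; methanol, CO
Why: Divalent palladium with CO and methanol (acetate as base) forms a methoxycarbonylpalladium chloride, which binds the strained cyclobutene and adds across it by syn migratory insertion, giving a cyclobutylpalladium with the metal on C2 and the first ester on C1 on the same face. This alkylpalladium cannot lose a β-hydride, because C3 and C4 are quaternary and the hydrogen on the neighbouring CH lies on the opposite face, so it takes up CO with retention and the acylpalladium is cleaved by methanol to the second ester; the zerovalent palladium released is returned to the divalent state by two equivalents of CuCl2. The closest known reaction type is the oxidative bis(methoxycarbonylation) of alkenes with PdCl2 and CuCl2 in buffered methanol, which gives cis diesters on the exposed face of cyclic and strained bicyclic alkenes, the acetate buffer steering it to the diester and away from Wacker-type methoxypalladation. No ring is closed in this step. The new stereocentres C1 and C2 are cis to each other because both C–C bonds are made from one palladium on one face. Their relation to C3 and C4 is decided by the face the metal takes: the exo face, flanked only by two angular methyl groups that splay away from the double bond, is expected to be preferred over the concave face, where the rigid anhydride ring and its three oxygens meet the chloride-bearing metal. The step therefore needs exo facial selectivity, no β-hydride loss and survival of the anhydride; the fold of the bicycle, the absence of a syn β-hydrogen and the doubly α-methylated, neopentyl-type anhydride carbonyls (with methanol kept dilute in THF) should secure them. Both esters thus end cis to the methyl groups and anti to the anhydride, and 4 is again meso.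

Step 3
Reactants: 5 methyl 2-methylacetoacetate
Product: 6 methyl (E)-3-methoxy-2-methylbut-2-enoate
Conditions: HC(OMe)3 (1.5 equiv), H2SO4 (cat.), 25 °C; then distil
Reagents that add atoms: trimethyl orthoformate, COC(OC)OC
Why: Acid-catalysed ketalisation of the ketone followed by loss of methanol gives the conjugated enol ether (enol ether formation with an orthoester). The more stable E isomer should predominate, and the geometry does not matter because it is erased in the dienolate.

Step 4
Reactants: 6 methyl (E)-3-methoxy-2-methylbut-2-enoate
Product: 8 1,3-dimethoxy-2-methyl-1-(trimethylsilyloxy)buta-1,3-diene, via lithium dienolate 7 (not isolated)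
Conditions: LiN(iPr)2 (1.1 equiv), THF, −78 °C; then Me3SiCl (1.2 equiv), −78 → 0 °C; evaporate, pentane, filter, distil
Reagents that add atoms: chlorotrimethylsilane, C[Si](C)(C)Cl
Why: The amide base removes a proton from the γ-methyl group of the β-methoxy enoate and the delocalised lithium dienolate is silylated on oxygen, the standard preparation of 1-alkoxy-1-silyloxy dienes (silyl ketene acetal formation). The diene is distilled and kept cold under argon as the single carbon nucleophile for both pyranone constructions; the geometry of its ketene acetal double bond is immaterial.

Step 5
Reactants: 4 dimethyl (1R,2S,3R,4S)-3,4-dimethylcyclobutane-1,2,3,4-tetracarboxylate 3,4-anhydride; 8 1,3-dimethoxy-2-methyl-1-(trimethylsilyloxy)buta-1,3-diene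
Product: 9 racemic 4-[(3E)-3,5-dimethoxy-4-methyl-5-oxopent-3-enoyl]-2,3-bis(methoxycarbonyl)-1,4-dimethylcyclobutane-1-carboxylic acid
Conditions: TiCl4 (1.2 equiv), CH2Cl2, −78 °C; then 8 (1.5 equiv), −78 → −40 °C; 1 M HCl
Reagents that add atoms: none
Why: Vinylogous Mukaiyama-type acylation: TiCl4 activates an anhydride carbonyl, the unsubstituted terminal CH2 of the silyl ketene acetal (its γ-carbon, the α-carbon being blocked by the methyl group) adds to it, and the tetrahedral intermediate collapses to a titanium carboxylate and the conjugated β-methoxy enoate with loss of Me3SiCl. The conditions are non-basic, so the C–H bonds next to the two esters are untouched; no stereocentre is formed, and attack at either enantiotopic carbonyl gives the racemate (the keto acid may sit partly as its lactol).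

Step 6
Reactants: 9 racemic keto acid
Product: 10 racemic 2,3-bis(methoxycarbonyl)-4-(4-methoxy-3-methyl-2-oxo-2H-pyran-6-yl)-1,4-dimethylcyclobutane-1-carboxylic acid
Conditions: DBU (2.5 equiv), toluene, 60 °C; aq. HCl
Reagents that add atoms: none
Why: Base-induced lactonisation: the enolate oxygen of the ketone attacks the methyl ester, which the E enoate already holds cis to the ketone-bearing methylene (6-exo-trig acyl substitution; any Z isomer equilibrates through the dienolate), and loss of methanol gives the 4-methoxy-2-pyranone with the methoxy group in place. The carboxylate is inert and DBU is too weak to epimerise the ester-bearing carbons.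

Step 7
Reactants: 10 racemic pyranone acid; 8 1,3-dimethoxy-2-methyl-1-(trimethylsilyloxy)buta-1,3-diene
Product: 12 racemic dimethyl 3-[(3E)-3,5-dimethoxy-4-methyl-5-oxopent-3-enoyl]-4-(4-methoxy-3-methyl-2-oxo-2H-pyran-6-yl)-3,4-dimethylcyclobutane-1,2-dicarboxylate, via acid chloride 11 (not isolated)
Conditions: (COCl)2 (1.5 equiv), DMF (cat.), CH2Cl2, 0 → 25 °C, evaporate; then 8 (1.5 equiv), Me3SiOTf (0.3 equiv), CH2Cl2, −78 → 20 °C; aq. NaHCO3
Reagents that add atoms: none
Why: The acid is converted to its chloride and the volatile by-products are removed; the chloride on C4 is trans to the C1 ester and cannot cyclise onto it. The same silyl ketene acetal is then acylated at its γ-carbon by the acid chloride, by far the most electrophilic carbonyl present, under silyl triflate catalysis (vinylogous Mukaiyama-type acylation), and no stereocentre is affected.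

Step 8
Reactants: 12 racemic keto enoate
Product: 13 dimethyl (1R,2S,3R,4S)-3,4-bis(4-methoxy-3-methyl-2-oxo-2H-pyran-6-yl)-3,4-dimethylcyclobutane-1,2-dicarboxylate (meso)
Conditions: DBU (1.5 equiv), toluene, 60 °C
Reagents that add atoms: none
Why: The same base-induced lactonisation as in step 6 closes the second pyranone; with two identical arms the compound is meso again.

Step 9
Reactants: 13 meso bis(pyranone) dimethyl ester
Product: 14 (1R,2S,3R,4S)-3,4-bis(4-methoxy-3-methyl-2-oxo-2H-pyran-6-yl)-3,4-dimethylcyclobutane-1,2-dicarboxylic acid (meso)
Conditions: Me3SnOH (8 equiv), ClCH2CH2Cl, 80 °C; aq. HCl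
Reagents that add atoms: trimethyltin hydroxide, C[Sn](C)(C)O
Why: Neutral ester cleavage by a tin hydroxide (acyl–oxygen cleavage through a tin carboxylate), a method used where hydroxide would epimerise α-centres or attack other acyl groups. The conjugated pyranone lactones are much less electrophilic than the two methyl esters, and C1 and C2 keep their configuration.

Step 10
Reactants: 14 meso diacid
Product: 15 meso 6,7-bis(4-methoxy-3-methyl-2-oxo-2H-pyran-6-yl)-6,7-dimethyl-3-oxabicyclo[3.2.0]heptane-2,4-dione (pyranones anti to the anhydride ring)
Conditions: Ac2O, 70 °C; evaporate
Reagents that add atoms: none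
Why: Cyclodehydration of a cis-1,2-diacid to the five-membered anhydride through the mixed anhydride; only the cis diacid can close, so the step also confirms that C1 and C2 were not epimerised.

Step 11
Reactants: 15 meso anhydride
Product: 16 (1S,2R,3S,4R)-2-(methoxycarbonyl)-3,4-bis(4-methoxy-3-methyl-2-oxo-2H-pyran-6-yl)-3,4-dimethylcyclobutane-1-carboxylic acid (IUPAC numbering from the acid carbon; target)
Conditions: quinidine (1.1 equiv), MeOH (3 equiv), toluene–CH2Cl2, −55 °C; then 1 M HCl wash
Reagents that add atoms: methanol, CO
Why: Alkaloid-mediated enantioselective methanolysis of a meso anhydride: the quinuclidine nitrogen acts as a general base and delivers methanol to one of the two enantiotopic carbonyls within the chiral ion pair. On the model for cis-fused succinic anhydrides quinidine should direct methanol to the carbonyl on C1, so that C1 carries the ester and C2 the acid; no stereocentre is formed or disturbed, and only the absolute sense is set.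

## Compound list

1 | 2,3-dimethylmaleic anhydride | CC1=C(C)C(=O)OC1=O | starting material
2 | acetylene | C#C | starting material
3 | (1R,5S)-1,5-dimethyl-3-oxabicyclo[3.2.0]hept-6-ene-2,4-dione (meso, cis-fused) | O=C1OC(=O)[C@@]2(C)C=C[C@@]12C | intermediate
4 | dimethyl (1R,2S,3R,4S)-3,4-dimethylcyclobutane-1,2,3,4-tetracarboxylate 3,4-anhydride (meso; esters cis to the methyls, anti to the anhydride) | COC(=O)[C@@H]1[C@H](C(=O)OC)[C@@](C)(C3=O)[C@@]1(C)C(=O)O3 | intermediate
5 | methyl 2-methylacetoacetate | CC(=O)C(C)C(=O)OC | starting material
6 | methyl (E)-3-methoxy-2-methylbut-2-enoate | CO/C(C)=C(\C)C(=O)OC | intermediate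
7 | lithium 1,3-dimethoxy-2-methylbuta-1,3-dien-1-olate | [Li+].[O-]C(OC)=C(C)C(OC)=C | intermediate (not isolated)
8 | 1,3-dimethoxy-2-methyl-1-(trimethylsilyloxy)buta-1,3-diene (ketene acetal geometry immaterial) | C=C(OC)C(C)=C(OC)O[Si](C)(C)C | intermediate
9 | racemic 4-[(3E)-3,5-dimethoxy-4-methyl-5-oxopent-3-enoyl]-2,3-bis(methoxycarbonyl)-1,4-dimethylcyclobutane-1-carboxylic acid (acid and acyl group on one face, esters and methyls on the other; one enantiomer drawn) | COC(=O)[C@@H]1[C@H](C(=O)OC)[C@@](C)(C(=O)C/C(OC)=C(/C)C(=O)OC)[C@@]1(C)C(=O)O | intermediate
10 | racemic 2,3-bis(methoxycarbonyl)-4-(4-methoxy-3-methyl-2-oxo-2H-pyran-6-yl)-1,4-dimethylcyclobutane-1-carboxylic acid (same relative configuration; one enantiomer drawn) | COC(=O)[C@@H]1[C@H](C(=O)OC)[C@@](C)(c2cc(OC)c(C)c(=O)o2)[C@@]1(C)C(=O)O | intermediate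
11 | racemic acid chloride of 10 | COC(=O)[C@@H]1[C@H](C(=O)OC)[C@@](C)(c2cc(OC)c(C)c(=O)o2)[C@@]1(C)C(=O)Cl | intermediate (not isolated)
12 | racemic dimethyl 3-[(3E)-3,5-dimethoxy-4-methyl-5-oxopent-3-enoyl]-4-(4-methoxy-3-methyl-2-oxo-2H-pyran-6-yl)-3,4-dimethylcyclobutane-1,2-dicarboxylate (one enantiomer drawn) | COC(=O)[C@@H]1[C@H](C(=O)OC)[C@@](C)(c2cc(OC)c(C)c(=O)o2)[C@@]1(C)C(=O)C/C(OC)=C(/C)C(=O)OC | intermediate
13 | dimethyl (1R,2S,3R,4S)-3,4-bis(4-methoxy-3-methyl-2-oxo-2H-pyran-6-yl)-3,4-dimethylcyclobutane-1,2-dicarboxylate (meso) | COC(=O)[C@@H]1[C@H](C(=O)OC)[C@@](C)(c2cc(OC)c(C)c(=O)o2)[C@@]1(C)c1cc(OC)c(C)c(=O)o1 | intermediate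
14 | (1R,2S,3R,4S)-3,4-bis(4-methoxy-3-methyl-2-oxo-2H-pyran-6-yl)-3,4-dimethylcyclobutane-1,2-dicarboxylic acid (meso) | OC(=O)[C@@H]1[C@H](C(=O)O)[C@@](C)(c2cc(OC)c(C)c(=O)o2)[C@@]1(C)c1cc(OC)c(C)c(=O)o1 | intermediate
15 | meso 6,7-bis(4-methoxy-3-methyl-2-oxo-2H-pyran-6-yl)-6,7-dimethyl-3-oxabicyclo[3.2.0]heptane-2,4-dione (pyranones anti to the anhydride ring) | O=C5[C@@H]1[C@H](C(=O)O5)[C@@](C)(c2cc(OC)c(C)c(=O)o2)[C@@]1(C)c1cc(OC)c(C)c(=O)o1 | intermediate
16 | (1S,2R,3S,4R)-2-(methoxycarbonyl)-3,4-bis(4-methoxy-3-methyl-2-oxo-2H-pyran-6-yl)-3,4-dimethylcyclobutane-1-carboxylic acid (CNP0481603.1) | COC(=O)[C@@H]1[C@H](C(=O)O)[C@@](C)(c2cc(OC)c(C)c(=O)o2)[C@@]1(C)c1cc(OC)c(C)c(=O)o1 | target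

## Step count and least certain steps

Total: 11 steps. Longest linear sequence: 9 steps (1, 2, 5, 6, 7, 8, 9, 10, 11 from compound 1, and equally 3, 4, 5, 6, 7, 8, 9, 10, 11 from compound 5).

**Step 2 (key step).**
- Most likely failure: insufficient facial discrimination. The exo face is not free, since it carries the two angular methyl groups, so its advantage over the anhydride-lined face is one of degree. Addition from the concave face would put the esters syn to the anhydride.
- Secondary failures: methoxypalladation in place of carbonylative insertion, slow turnover at an alkene flanked by two quaternary carbons, and partial methanolysis of the anhydride.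
- Fallback: this sets out from 1 and returns at 4. Sensitised crossed [2+2] photocycloaddition of 1 with maleic anhydride A6 should give the cis,anti,cis dianhydride F1, in which the anti relationship is set in the cycloaddition itself. Methanol at room temperature should open only the unsubstituted anhydride, giving the racemic half-ester F2. Esterification of its acid with (trimethylsilyl)diazomethane gives 4.

**Step 1.**
- Most likely failure: photodimerisation of triplet 1, and cycloaddition of 1 to the cyclobutene of 3 once it builds up, because acetylene is a dilute and poor trap.
- Fallback: this sets out from 1 and returns at 3. Irradiation of 1 in the presence of a large excess of 1,2-dichloroethene should give the 6,7-dichloro adduct F3. Reductive elimination with activated Zn dust in Ac2O–toluene at 80 °C then forms the cyclobutene 3.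

**Step 5.**
- Most likely failure: sluggish addition to the doubly α-substituted anhydride carbonyl, so that the silyl ketene acetal is consumed by the Lewis acid first, or dehydration of the titanium-bound lactol form of the product to an enol lactone in place of the open keto acid.
- Fallback: this sets out from 6 and 4 and returns at 9. The lithium dienolate 7 is generated directly from 6 with LiN(iPr)2 (2.2 equiv) in THF at −78 °C and treated with 4 at −78 → −40 °C. Under these anionic conditions the anhydride opens irreversibly to a lithium carboxylate that cannot lactonise onto the new ketone, and the second equivalent of dienolate is taken up by the acidic methylene of the product. Acidification with aqueous HCl gives 9.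

**Step 7.**
- Most likely failure: slow intermolecular acylation at an acid chloride flanked by two quaternary carbons, so that the activated acyl group is captured by C5' of the neighbouring pyranone or the diene is lost to protodesilylation.
- Fallback: this sets out from 11 and returns at 13. The more nucleophilic dianion of 5 (NaH, then n-BuLi, THF) is acylated by 11 at −78 °C to give the 3,5-diketo ester F4. DBU in toluene lactonises F4 to the 4-hydroxypyranone F5, and Me2SO4 with K2CO3 in acetone methylates the hydroxyl to give 13. No free carboxylic acid is present at this stage, so the methylation is unambiguous.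

**Step 9.**
- Most likely failure: incomplete cleavage of the second, crowded ester, or attack of the reagent on a pyranone lactone. With hydroxide bases, ring opening of the pyranones and epimerisation at C1/C2 would be the concern.
- Fallback: this sets out from 13 and returns at 16, bypassing 14 and 15. Pig liver esterase in pH 7 phosphate buffer with DMSO as cosolvent hydrolyses one enantiotopic methyl ester directly. Which ester the enzyme cleaves cannot be predicted for so substituted a substrate and would have to be established on the product.

**Step 11.**
- Most likely failure: low enantioselectivity, or delivery of methanol to the other carbonyl, because the two pyranone-bearing quaternary carbons lie outside the range on which the selectivity model is based.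
- Fallback: this sets out from 15 and returns at 16, and it inverts the roles of the two carboxyls. Quinine with benzyl alcohol in toluene at −55 °C should place a benzyl ester on C2 and give the half-ester F6. (Trimethylsilyl)diazomethane methylates the acid on C1 to give the methyl benzyl diester F7. Hydrogenolysis (H2, palladium on carbon, EtOAc, stopped at consumption of F7) frees the C2 acid. Either alkaloid can thus be used for the required enantiomer, whichever proves more selective.

## Further compounds

F1 | step 2 | cis,anti,cis-1,2-dimethylcyclobutane-1,2,3,4-tetracarboxylic dianhydride (meso) | O=C2[C@@H]1[C@H](C(=O)O2)[C@@](C)(C3=O)[C@@]1(C)C(=O)O3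
F2 | step 2 | racemic 2-(methoxycarbonyl)-3,4-dimethylcyclobutane-1,3,4-tricarboxylic acid 3,4-anhydride (half-ester; one enantiomer drawn) | COC(=O)[C@@H]1[C@H](C(=O)O)[C@@](C)(C3=O)[C@@]1(C)C(=O)O3
F3 | step 1 | 6,7-dichloro-1,5-dimethyl-3-oxabicyclo[3.2.0]heptane-2,4-dione (cis-fused; mixture of chloride stereoisomers) | O=C1OC(=O)[C@@]2(C)C(Cl)C(Cl)[C@@]12C
F0 | step 5 | none | none
F4 | step 7 | racemic dimethyl 3-(5-methoxy-4-methyl-3,5-dioxopentanoyl)-4-(4-methoxy-3-methyl-2-oxo-2H-pyran-6-yl)-3,4-dimethylcyclobutane-1,2-dicarboxylate (one enantiomer drawn; epimers at the side-chain methine) | COC(=O)[C@@H]1[C@H](C(=O)OC)[C@@](C)(c2cc(OC)c(C)c(=O)o2)[C@@]1(C)C(=O)CC(=O)C(C)C(=O)OC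
F5 | step 7 | racemic dimethyl 3-(4-hydroxy-3-methyl-2-oxo-2H-pyran-6-yl)-4-(4-methoxy-3-methyl-2-oxo-2H-pyran-6-yl)-3,4-dimethylcyclobutane-1,2-dicarboxylate (one enantiomer drawn) | COC(=O)[C@@H]1[C@H](C(=O)OC)[C@@](C)(c2cc(OC)c(C)c(=O)o2)[C@@]1(C)c1cc(O)c(C)c(=O)o1
F0 | step 9 | none | none
F6 | step 11 | 2-(benzyloxycarbonyl)-3,4-bis(4-methoxy-3-methyl-2-oxo-2H-pyran-6-yl)-3,4-dimethylcyclobutane-1-carboxylic acid (benzyl ester on C2, acid on C1) | OC(=O)[C@@H]1[C@H](C(=O)OCc5ccccc5)[C@@](C)(c2cc(OC)c(C)c(=O)o2)[C@@]1(C)c1cc(OC)c(C)c(=O)o1
F7 | step 11 | 2-benzyl 1-methyl 3,4-bis(4-methoxy-3-methyl-2-oxo-2H-pyran-6-yl)-3,4-dimethylcyclobutane-1,2-dicarboxylate (methyl ester on C1, benzyl ester on C2) | COC(=O)[C@@H]1[C@H](C(=O)OCc5ccccc5)[C@@](C)(c2cc(OC)c(C)c(=O)o2)[C@@]1(C)c1cc(OC)c(C)c(=O)o1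
A1 | alternative 1 | 1-tert-butyl 2-methyl 3,4-diformyl-3,4-dimethylcyclobutane-1,2-dicarboxylate | COC(=O)[C@@H]1[C@H](C(=O)OC(C)(C)C)[C@@](C)(C=O)[C@@]1(C)C=O
A2 | alternative 1 | 1,3-dimethoxy-2-methyl-1-(trimethylsilyloxy)buta-1,3-diene | C=C(OC)C(C)=C(OC)O[Si](C)(C)C
A3 | alternative 1 | 1-tert-butyl 2-methyl 3,4-bis(4-methoxy-3-methyl-2-oxo-5,6-dihydro-2H-pyran-6-yl)-3,4-dimethylcyclobutane-1,2-dicarboxylate | COC(=O)[C@@H]1[C@H](C(=O)OC(C)(C)C)[C@@](C)([C@H]2CC(OC)=C(C)C(=O)O2)[C@@]1(C)[C@@H]1CC(OC)=C(C)C(=O)O1
A4 | alternative 2 | dimethyl meso-3,4-diacetyl-3,4-dimethylpyrrolidine-2,5-dicarboxylate (esters cis to each other and to the methyls) | COC(=O)[C@@H]1N[C@H](C(=O)OC)[C@@](C)(C(C)=O)[C@@]1(C)C(C)=O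
A5 | alternative 2 | dimethyl meso-3,4-diacetyl-3,4-dimethylcyclobutane-1,2-dicarboxylate | COC(=O)[C@@H]1[C@H](C(=O)OC)[C@@](C)(C(C)=O)[C@@]1(C)C(C)=O
A6 | alternative 3 | maleic anhydride | O=C1OC(=O)C=C1
A7 | alternative 3 | cis,anti,cis-1,2-dimethylcyclobutane-1,2,3,4-tetracarboxylic dianhydride (meso) | O=C2[C@@H]1[C@H](C(=O)O2)[C@@](C)(C3=O)[C@@]1(C)C(=O)O3
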